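**Retrosynthetic overview**
1. Target 9 ⇒ epoxide 8: the dihydrofuran O1–C2 bond comes from 5-exo opening of a prenyl epoxide by the enol oxygen on C5 of the dienone (stereospecific, inversion at C2).
2. Epoxide 8 ⇒ lupulone 7: catalyst-controlled oxygen transfer to one of the two enantiotopic C6 prenyl groups; this C–O bond formation sets both stereocentres.
3. Lupulone 7 ⇒ deoxyhumulone 6 ⇒ monoprenyl ketone 5 ⇒ phlorisovalerophenone 3, one prenyl bromide 4 per step; the last C-prenylation dearomatises the ring and creates the gem-diprenyl carbon.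
4. Ketone 3 ⇒ phloroglucinol 1 + isovaleryl chloride 2 (Friedel–Crafts acylation).
5. Ring order: the six-membered carbocycle is the dearomatised arene (step 4); the dihydrofuran is closed last (step 5).

The facial sense of the ligand in step 5 is not asserted; both enantiomers are equally available, and the first run shows which one gives the (2S,3aS) series. Dienones are drawn in the tautomer of the target SMILES; positions of 7 and 8 use cyclohexadienone numbering (C1 ketone, C2 acyl, C3 OH, C4 prenyl, C5 OH, C6 quaternary), positions of 9 use benzofuran numbering.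

**Step 1**
Reactants: 1 phloroglucinol; 2 isovaleryl chloride (3-methylbutanoyl chloride)
Product: 3 phlorisovalerophenone
Conditions: AlCl3 (3.5 equiv), PhNO2/CH2Cl2, 0 to 45 °C; then 1 M HCl
Reagents that add atoms: none
Why: Friedel–Crafts acylation of the triply activated arene stops at monoacylation because the hydrogen-bonded aryl ketone is deactivated; no stereocentre is formed.

**Step 2**
Reactants: 3 phlorisovalerophenone; 4 prenyl bromide (1-bromo-3-methylbut-2-ene, 1.0 equiv, slow addition)
Product: 5 monoprenyl ketone, 3-methyl-1-[2,4,6-trihydroxy-3-(3-methylbut-2-en-1-yl)phenyl]butan-1-one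
Conditions: 10% aq KOH, 0 °C, Ar; then 2 M HCl; chromatography (unreacted 3 recovered)
Reagents that add atoms: none
Why: Phenoxide C-alkylation (C-prenylation) in water, where hydrogen bonding to the phenoxide oxygens steers the allylic bromide to carbon; the two free ring positions of 3 are equivalent, so one equivalent of 4 gives a single mono-C-prenyl ketone and no stereocentre.

**Step 3**
Reactants: 5 monoprenyl ketone; 4 prenyl bromide (1.05 equiv)
Product: 6 deoxyhumulone, 3-methyl-1-[2,4,6-trihydroxy-3,5-bis(3-methylbut-2-en-1-yl)phenyl]butan-1-one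
Conditions: 10% aq KOH, 0 °C to rt, Ar; then 2 M HCl; chromatography
Reagents that add atoms: none
Why: A second phenoxide C-prenylation takes the only remaining ring CH, which is favoured over attack at the already substituted carbon because the product re-aromatises; no stereocentre is formed.

**Step 4**
Reactants: 6 deoxyhumulone; 4 prenyl bromide (1.1 equiv)
Product: 7 lupulone
Conditions: liquid NH3/Et2O, −40 °C; evaporation; then 2 M HCl; chromatography
Reagents that add atoms: none
Why: Dearomatising C-prenylation of the ammonium phenoxide at one of the two equivalent prenyl-bearing ring carbons (the classical hop β-acid alkenylation) gives the gem-diprenyl dienone; C6 carries two identical prenyls, so no stereocentre arises.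

**Step 5**
Reactants: 7 lupulone
Product: 9 (2S,3aS)-6-hydroxy-2-(2-hydroxypropan-2-yl)-5-(3-methylbutanoyl)-3a,7-bis(3-methylbut-2-en-1-yl)-3,3a-dihydro-1-benzofuran-4(2H)-one (target CNP0203294.1), via epoxide 8 (not isolated)
Conditions: Hf(OtBu)4 (10 mol%), N,N'-(trans-cyclohexane-1,2-diyl)bis(N-hydroxy-2,2-diphenylacetamide) (12 mol%, enantiomer chosen for the (2S,3aS) configuration of 9), 1,3-dimethyltetrahydropyrimidin-2(1H)-one (DMPU, 20 mol%), cumene hydroperoxide (1.05 equiv), 4 Å MS, toluene, 0 °C, Ar; then K2CO3, MeOH, 23 °C
Reagents that add atoms: cumene hydroperoxide, CC(C)(OO)c1ccccc1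
Why: Proposed new method: lupulone binds the Hf(OtBu)4/bis-hydroxamate complex by protonolysis as the six-membered chelate of its acyl oxygen and the oxygen on C1, which holds the two C6 prenyls above and below the chelate plane next to the cumylperoxide bound to tetravalent hafnium (the O–C1–C6–CH2–CH=C tether has the length of a bishomoallylic alkoxide), so oxygen is delivered to a C6 prenyl and not to the remote C4 prenyl or the enol carbons; the twofold-symmetric ligand pocket selects one enantiotopic prenyl and one olefin face, giving the (R)-epoxide on the prenyl that makes C6 (S) (an error in either choice gives a separable diastereomer, not the enantiomer); the free enolate oxygen on C5, more nucleophilic than the acyl-flanked oxygen on C1 of the triketone unit, then opens the epoxide 5-exo at its secondary carbon with inversion under K2CO3/MeOH, closing the O1–C2 bond of 9 and setting C2 as (S) with C3a (S); closest known reaction type: bis-hydroxamic acid/group 4 alkoxide asymmetric epoxidation of homoallylic and bishomoallylic alcohols and vanadium-catalysed epoxidation–cycloetherification of bishomoallylic alcohols, here extended to an enolised β-triketone as directing group and to desymmetrisation of a gem-diprenyl quaternary carbon.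

**Compound list**
1 | phloroglucinol (benzene-1,3,5-triol) | Oc1cc(O)cc(O)c1 | starting material
2 | isovaleryl chloride (3-methylbutanoyl chloride) | CC(C)CC(=O)Cl | starting material
3 | phlorisovalerophenone, 3-methyl-1-(2,4,6-trihydroxyphenyl)butan-1-one | CC(C)CC(=O)c1c(O)cc(O)cc1O | intermediate
4 | prenyl bromide (1-bromo-3-methylbut-2-ene) | CC(C)=CCBr | starting material
5 | monoprenyl ketone, 3-methyl-1-[2,4,6-trihydroxy-3-(3-methylbut-2-en-1-yl)phenyl]butan-1-one | CC(C)CC(=O)c1c(O)cc(O)c(CC=C(C)C)c1O | intermediate
6 | deoxyhumulone, 3-methyl-1-[2,4,6-trihydroxy-3,5-bis(3-methylbut-2-en-1-yl)phenyl]butan-1-one | CC(C)CC(=O)c1c(O)c(CC=C(C)C)c(O)c(CC=C(C)C)c1O | intermediate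
7 | lupulone, 3,5-dihydroxy-2-(3-methylbutanoyl)-4,6,6-tris(3-methylbut-2-en-1-yl)cyclohexa-2,4-dien-1-one (achiral) | CC(C)=CCC1=C(O)C(CC=C(C)C)(CC=C(C)C)C(=O)C(C(=O)CC(C)C)=C1O | intermediate
8 | (6S)-6-{[(2R)-3,3-dimethyloxiran-2-yl]methyl}-3,5-dihydroxy-2-(3-methylbutanoyl)-4,6-bis(3-methylbut-2-en-1-yl)cyclohexa-2,4-dien-1-one | CC(C)=CCC1=C(O)[C@@](C[C@H]2OC2(C)C)(CC=C(C)C)C(=O)C(C(=O)CC(C)C)=C1O | intermediate
9 | (2S,3aS)-6-hydroxy-2-(2-hydroxypropan-2-yl)-5-(3-methylbutanoyl)-3a,7-bis(3-methylbut-2-en-1-yl)-3,3a-dihydro-1-benzofuran-4(2H)-one | CC(C)=CCC1=C2O[C@H](C(C)(C)O)C[C@]2(CC=C(C)C)C(=O)C(C(=O)CC(C)C)=C1O | target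

**Totals**
Total step count: 5. Longest linear sequence: 5 (from phloroglucinol).

**Steps most likely to fail, with fallbacks**

Step 5 (proposed new method) is the largest risk. The possible failures are:
- chelation at the acyl oxygen and the oxygen on C3, which would direct oxygen to the C4 prenyl;
- product inhibition by the triketone product;
- weak discrimination of the two C6 prenyls;
- 6-endo closure to a pyran, or closure through the oxygen on C1 instead of the one on C5.

The fallback uses known chemistry, sets out from 7 and comes back at 9. Lupulone 7 is treated with 1,2:4,5-di-O-isopropylidene-β-D-erythro-2,3-hexodiulo-2,6-pyranose (the D-fructose-derived Shi ketone, 0.3 equiv), KHSO5 (1.05 equiv, as 2KHSO5·KHSO4·K2SO4), K2CO3 and Bu4NHSO4 in MeCN/dimethoxymethane/aqueous buffer (pH 10.5) at 0 °C. The chiral dioxirane gives (R)-epoxides of trisubstituted olefins under reagent control but cannot tell the two C6 prenyls apart. Epoxide 8 therefore forms together with its C6 epimer, (6R)-6-{[(2R)-3,3-dimethyloxiran-2-yl]methyl}-3,5-dihydroxy-2-(3-methylbutanoyl)-4,6-bis(3-methylbut-2-en-1-yl)cyclohexa-2,4-dien-1-one F2. Both close 5-exo in the basic medium: 8 gives the target 9, and F2 gives the 3a-epimer (2S,3aR)-6-hydroxy-2-(2-hydroxypropan-2-yl)-5-(3-methylbutanoyl)-3a,7-bis(3-methylbut-2-en-1-yl)-3,3a-dihydro-1-benzofuran-4(2H)-one F3. F3 and the constitutional isomers from C4-prenyl epoxidation are removed by preparative HPLC. C2 is still set as (S); the price is that at most about a third of the material becomes 9.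

Step 4 may give O-prenyl ethers, a tetraprenyl dienone or N-prenylation of the solvent ammonia, with low yield of 7. The fallback sets out from 6 and comes back at 7. Deoxyhumulone 6 is allylated at carbon with allyl methyl carbonate (C=CCOC(=O)OC) and Pd(PPh3)4 (zerovalent palladium, 5 mol%) in THF at rt. The soft π-allyl electrophile attacks a prenyl-bearing ring carbon in a dearomatising Tsuji–Trost reaction and gives racemic 3,5-dihydroxy-2-(3-methylbutanoyl)-4,6-bis(3-methylbut-2-en-1-yl)-6-(prop-2-en-1-yl)cyclohexa-2,4-dien-1-one F1. Cross-metathesis of F1 with 2-methylbut-2-ene (CC=C(C)C, large excess) and second-generation Grubbs catalyst RuCl2(=CHPh)(PCy3)(H2IMes) (5 mol%) in CH2Cl2 at 40 °C then converts the monosubstituted allyl olefin into a prenyl group. The trisubstituted prenyl olefins undergo only degenerate exchange, so achiral 7 results and the stereocentre of F1 disappears.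

Step 2 may give a mixture of 3, 5, 6 and O-prenyl ethers that is hard to separate. The fallback sets out from 3 and comes back at 5. The prenyl group is introduced by acid-mediated aromatic substitution on the neutral arene instead of phenoxide alkylation: 2-methylbut-3-en-2-ol (CC(C)(O)C=C, 1.0 equiv) and BF3·OEt2 (0.5 equiv) in dioxane at rt (Friedel–Crafts-type prenylation, short reaction time to avoid chroman formation). O-alkylation and gem-dialkylation are not possible under these conditions. This fallback makes no compound outside the list (F0).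

**Further compounds**
F0 | step 2 | none | none
F1 | step 4 | racemic 3,5-dihydroxy-2-(3-methylbutanoyl)-4,6-bis(3-methylbut-2-en-1-yl)-6-(prop-2-en-1-yl)cyclohexa-2,4-dien-1-one | CC(C)=CCC1=C(O)C(CC=C)(CC=C(C)C)C(=O)C(C(=O)CC(C)C)=C1O
F2 | step 5 | (6R)-6-{[(2R)-3,3-dimethyloxiran-2-yl]methyl}-3,5-dihydroxy-2-(3-methylbutanoyl)-4,6-bis(3-methylbut-2-en-1-yl)cyclohexa-2,4-dien-1-one | CC(C)=CCC1=C(O)[C@](C[C@H]2OC2(C)C)(CC=C(C)C)C(=O)C(C(=O)CC(C)C)=C1O
F3 | step 5 | (2S,3aR)-6-hydroxy-2-(2-hydroxypropan-2-yl)-5-(3-methylbutanoyl)-3a,7-bis(3-methylbut-2-en-1-yl)-3,3a-dihydro-1-benzofuran-4(2H)-one | CC(C)=CCC1=C2O[C@H](C(C)(C)O)C[C@@]2(CC=C(C)C)C(=O)C(C(=O)CC(C)C)=C1O
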